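**Strategy.** The route rests on disconnecting the C6–C1 bond of the spiro[5.5]undecane (C6 spiro; ring B = C1–C5; ring A = C7–C11). C6 is a quaternary carbon wedged between C7 (Me, O) and C11 (Me2), out of reach of ionic C–C bond formation but well suited to a tertiary radical. One hydrogen-atom-transfer operation on an exocyclic alkylidene ynone generates that radical, closes ring B as the 1-en-3-one and sets the spiro centre. The precursor is an (E)-1-cyclohexylidenepent-4-yn-3-one whose ring A already carries the equatorial C9 bromide and a silylated axial C7 oxygen, which steer the facial course. Ring A comes from ketoisophorone; a Wittig bromomethylenation finishes the diene.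

Key step: step 11

**Remarks on the chemistry (assumptions)**
- Target numbering: C1=C2, C3 (=CHBr), C4, C5, spiro C6, C7 (Me, OH), C8, C9 (Br), C10, C11 (Me2); the target is (3E,6S,7S,9R). Monocyclic intermediates use cyclohexanone numbering: C1 (later C6), C2 (CMe2, later C11), C4 (later C9), C6 (later C7).
- The C9 bromide is installed before the cyclisation. With Br equatorial and trans to the C7 oxygen, the only low-energy ring-A chair has the C7–O bond axial, so no cyclic diol tether is needed; such a tether would force a syn-triaxial Me/O/O arrangement. The strongly basic and acidic steps are also kept away from a late-stage secondary alcohol.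
- Compounds 11–17 are drawn and named as E alkylidene isomers; a Z component is expected and is carried along, because hydrogen-atom transfer erases this geometry.
- The carbinol centres of 10 and 16 are of no consequence (removed in the following step); 10 is drawn as the expected epimer.

**Route**

Step 1
Reactants: 1 ketoisophorone
Product: 3 (4R,6R)-4-hydroxy-2,2,6-trimethylcyclohexan-1-one (actinol), via levodione 2 (not isolated)
Conditions: ene-reductase OYE2, then levodione reductase; NAD(P)+ (cat.), D-glucose, glucose dehydrogenase, phosphate buffer pH 7, 30 °C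
Reagents that add atoms: none
Why: Known two-enzyme cascade (ene-reductase conjugate reduction, then levodione reductase): hydride adds to the enedione C=C to give the (6R)-dione and the second enzyme reduces only the unhindered C4 carbonyl from one face, setting C4 as R, the centre that becomes C9 of the target.

Step 2
Reactants: 3 actinol
Product: 4 (5R)-1,3,3-trimethyl-2,5-bis(triethylsilyloxy)cyclohex-1-ene
Conditions: TESOTf (2.4 equiv), Et3N, CH2Cl2, 0 °C → rt
Reagents that add atoms: triethylsilyl trifluoromethanesulfonate, CC[Si](CC)(CC)OS(=O)(=O)C(F)(F)F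
Why: Soft enolisation with a silyl triflate and amine: the ketone can enolise only toward C6, its single α-CH, and the C4 hydroxyl is silylated in the same operation, so C6 becomes planar while C4 is untouched.

Step 3
Reactants: 4 bis-silyl enol ether
Product: 7 (4S,6S)-4-hydroxy-2,2,6-trimethyl-6-(triethylsilyloxy)cyclohexan-1-one, via silyloxy epoxide 5 (not isolated), via bis(triethylsilyl) ketone 6 (not isolated)
Conditions: mCPBA, NaHCO3, CH2Cl2, −20 → 0 °C; then PPTS (cat.), MeOH, 0 °C
Reagents that add atoms: mCPBA, OOC(=O)c1cccc(Cl)c1
Why: Rubottom oxidation: the peracid epoxidises the enol ether anti to the pseudoaxial C2 methyl of the half-chair that keeps C4–OTES equatorial, i.e. on the face of the C4 oxygen, and epoxide opening with 1,4-silyl shift gives the cis-4,6-dioxygenated ketone (new C6 centre, S), after which mild acid methanolysis removes only the unhindered secondary silyl ether.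

Step 4
Reactants: 7 hydroxy ketone
Product: 8 (4R,6S)-4-bromo-2,2,6-trimethyl-6-(triethylsilyloxy)cyclohexan-1-one
Conditions: PPh3, CBr4, 2,6-lutidine, CH2Cl2, 0 °C → rt
Reagents that add atoms: carbon tetrabromide, BrC(Br)(Br)Br
Why: Appel reaction: bromide displaces the secondary oxyphosphonium by SN2 with inversion at C4 (now R), putting Br trans to the C6 oxygen, while the tertiary silyl ether and the non-enolisable ketone cannot react.

Step 5
Reactants: 8 bromo ketone; 9 allylmagnesium bromide
Product: 10 (1R,4R,6S)-4-bromo-2,2,6-trimethyl-1-(prop-2-en-1-yl)-6-(triethylsilyloxy)cyclohexan-1-ol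
Conditions: allylMgBr (Et2O), THF, −78 → −20 °C; aq NH4Cl
Reagents that add atoms: allylmagnesium bromide, C=CC[Mg]Br
Why: Grignard 1,2-addition: allylmagnesium halides add through a compact cyclic transition state even to ketones flanked by two quaternary carbons, at −78 °C the alkyl bromide and silyl ether are inert, and the new carbinol centre (allyl expected anti to the axial OTES) is erased in step 6.

Step 6
Reactants: 10 tertiary homoallylic alcohol
Product: 11 (4R,6S)-4-bromo-2,2,6-trimethyl-1-[(E)-prop-2-en-1-ylidene]-6-(triethylsilyloxy)cyclohexane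
Conditions: Burgess reagent, toluene, 50 °C
Reagents that add atoms: none
Why: Burgess dehydration (syn-elimination of the sulfamate): C2 and C6 are quaternary, so the only β-hydrogens sit on the allyl CH2 and the conjugated exocyclic diene is the sole possible alkene, its E/Z ratio being irrelevant.

Step 7
Reactants: 11 diene
Product: 13 (E)-3-[(4R,6S)-4-bromo-2,2,6-trimethyl-6-(triethylsilyloxy)cyclohexylidene]propan-1-ol, via alkylborane 12 (not isolated)
Conditions: 9-BBN, THF, 0 °C → rt; then 30% H2O2, aq NaOAc, 0 °C
Reagents that add atoms: hydrogen peroxide, OO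
Why: Hydroboration–oxidation: 9-BBN places boron on the terminal CH2 of the monosubstituted alkene and cannot reach the trisubstituted alkene buried between C2 and C6, and buffered peroxide oxidation with retention gives the primary homoallylic alcohol without disturbing Br or OTES.

Step 8
Reactants: 13 homoallylic alcohol
Product: 14 (E)-3-[(4R,6S)-4-bromo-2,2,6-trimethyl-6-(triethylsilyloxy)cyclohexylidene]propanal
Conditions: Dess–Martin periodinane, NaHCO3, CH2Cl2, 0 °C → rt; used crude
Reagents that add atoms: none
Why: Dess–Martin oxidation under bicarbonate buffer gives the β,γ-unsaturated aldehyde without base, so the alkene stays out of conjugation (that shift would need protonation at the shielded ring carbon).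

Step 9
Reactants: 14 aldehyde; 15 ethynylmagnesium bromide
Product: 16 (E)-1-[(4R,6S)-4-bromo-2,2,6-trimethyl-6-(triethylsilyloxy)cyclohexylidene]pent-4-yn-3-ol (both carbinol epimers)
Conditions: HC≡CMgBr (THF), THF, −78 → 0 °C; aq NH4Cl
Reagents that add atoms: ethynylmagnesium bromide, C#C[Mg]Br
Why: Grignard addition of the acetylide to the aldehyde is far faster than any reaction at the hindered equatorial bromide, and the carbinol centre it creates is oxidised away in step 10.

Step 10
Reactants: 16 propargylic alcohol
Product: 17 (E)-1-[(4R,6S)-4-bromo-2,2,6-trimethyl-6-(triethylsilyloxy)cyclohexylidene]pent-4-yn-3-one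
Conditions: Dess–Martin periodinane, NaHCO3, CH2Cl2, 0 °C; short silica pad, used at once
Reagents that add atoms: none
Why: Dess–Martin oxidation of the propargylic alcohol delivers the terminal ynone under neutral conditions that leave the doubly activated CH2 and the alkene in place.

Step 11
Reactants: 17 alkylidene ynone
Product: 18 (6S,7S,9R)-9-bromo-7,11,11-trimethyl-7-(triethylsilyloxy)spiro[5.5]undec-1-en-3-one
Conditions: Fe(acac)3 (0.5 equiv), PhSiH3 (2.5 equiv), EtOH/ethylene glycol 5:1, degassed, 0.01 M, 60 °C
Reagents that add atoms: none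
Why: Proposed new method: an iron hydride formed from Fe(acac)3 and PhSiH3 transfers H• to the exocyclic CH, so both alkene isomers give the same tertiary ring-A radical (future C6), which attacks the terminal β-carbon of the ynone; the α-keto vinyl radical is then reduced and protonated (or takes H from the silane) to give the cis-enone. The closest known reactions are intermolecular iron-hydride reductive couplings of trisubstituted alkenes with enones that build quaternary carbons, and 6-endo radical closures onto ynones; their union in an intramolecular alkene–ynone coupling is not established. Ring B closes 6-endo-dig, the polarity-matched mode, because 5-exo closure would require attack at the electron-rich α-carbon. The new spiro centre C6 is controlled by ring A: with Br equatorial at C9 the chair places the C7–OTES bond and one C11 methyl axial on the same face, flanking the radical, so the alkyne carbon bonds on the opposite face (axial, anti to the C7 oxygen) and the CH2CH2 arm ends equatorial, cis to that oxygen. The step also needs chemoselective hydrogen-atom transfer to the electron-rich alkene in the presence of the ynone and the secondary bromide, which the preference of the iron hydride for electron-rich alkenes, high dilution and exclusion of oxygen should secure.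

Step 12
Reactants: 18 spiro enone; 19 (bromomethyl)triphenylphosphonium bromide
Product: 20 (3E,6S,7S,9R)-9-bromo-3-(bromomethylidene)-7,11,11-trimethyl-7-(triethylsilyloxy)spiro[5.5]undec-1-ene
Conditions: 19, KOtBu, THF, −78 °C; then 18, −78 °C → rt; E isomer separated by chromatography (AgNO3–silica if needed)
Reagents that add atoms: (bromomethyl)triphenylphosphonium bromide, BrC[P+](c1ccccc1)(c1ccccc1)c1ccccc1.[Br-]
Why: Wittig olefination with the bromomethylene ylide attacks the enone carbonyl 1,2 at −78 °C, little kinetic E/Z preference is expected so the E isomer (Br syn to C4H2) is separated, and the equatorial C9 bromide is badly aligned for E2 with the hindered base.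

Step 13
Reactants: 20 silyl-protected bromodiene
Product: 21 (3E,6S,7S,9R)-9-bromo-3-(bromomethylidene)-7,11,11-trimethylspiro[5.5]undec-1-en-7-ol (target)
Conditions: HF·pyridine, pyridine/THF, 0 °C → rt
Reagents that add atoms: none
Why: Fluoride-mediated silyl ether cleavage under pyridine-buffered conditions frees the tertiary C7 alcohol without ionising it and leaves the diene and both C–Br bonds untouched.

**Compound list**

1 | ketoisophorone (2,6,6-trimethylcyclohex-2-ene-1,4-dione) | CC1=CC(=O)CC(C)(C)C1=O | starting material
2 | (6R)-levodione, (6R)-2,2,6-trimethylcyclohexane-1,4-dione | CC1(C)CC(=O)C[C@@H](C)C1=O | intermediate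
3 | (4R,6R)-actinol, (4R,6R)-4-hydroxy-2,2,6-trimethylcyclohexan-1-one | CC1(C)C[C@H](O)C[C@@H](C)C1=O | intermediate
4 | (5R)-1,3,3-trimethyl-2,5-bis(triethylsilyloxy)cyclohex-1-ene | CC1(C)C[C@H](O[Si](CC)(CC)CC)CC(C)=C1O[Si](CC)(CC)CC | intermediate
5 | 2,2,6-trimethyl-1,4-bis(triethylsilyloxy)-7-oxabicyclo[4.1.0]heptane, epoxide oxygen cis to the C4 oxygen | CC1(C)C[C@H](O[Si](CC)(CC)CC)C[C@]2(C)O[C@]12O[Si](CC)(CC)CC | intermediate
6 | (4S,6S)-2,2,6-trimethyl-4,6-bis(triethylsilyloxy)cyclohexan-1-one | CC1(C)C[C@H](O[Si](CC)(CC)CC)C[C@](C)(O[Si](CC)(CC)CC)C1=O | intermediate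
7 | (4S,6S)-4-hydroxy-2,2,6-trimethyl-6-(triethylsilyloxy)cyclohexan-1-one | CC1(C)C[C@H](O)C[C@](C)(O[Si](CC)(CC)CC)C1=O | intermediate
8 | (4R,6S)-4-bromo-2,2,6-trimethyl-6-(triethylsilyloxy)cyclohexan-1-one | CC1(C)C[C@@H](Br)C[C@](C)(O[Si](CC)(CC)CC)C1=O | intermediate
9 | allylmagnesium bromide | C=CC[Mg]Br | starting material
10 | (1R,4R,6S)-4-bromo-2,2,6-trimethyl-1-(prop-2-en-1-yl)-6-(triethylsilyloxy)cyclohexan-1-ol | CC1(C)C[C@@H](Br)C[C@](C)(O[Si](CC)(CC)CC)[C@@]1(O)CC=C | intermediate
11 | (4R,6S)-4-bromo-2,2,6-trimethyl-1-[(E)-prop-2-en-1-ylidene]-6-(triethylsilyloxy)cyclohexane | CC1(C)C[C@@H](Br)C[C@](C)(O[Si](CC)(CC)CC)/C1=C/C=C | intermediate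
12 | 9-{(E)-3-[(4R,6S)-4-bromo-2,2,6-trimethyl-6-(triethylsilyloxy)cyclohexylidene]propyl}-9-borabicyclo[3.3.1]nonane | CC1(C)C[C@@H](Br)C[C@](C)(O[Si](CC)(CC)CC)/C1=C/CCB1C2CCCC1CCC2 | intermediate
13 | (E)-3-[(4R,6S)-4-bromo-2,2,6-trimethyl-6-(triethylsilyloxy)cyclohexylidene]propan-1-ol | CC1(C)C[C@@H](Br)C[C@](C)(O[Si](CC)(CC)CC)/C1=C/CCO | intermediate
14 | (E)-3-[(4R,6S)-4-bromo-2,2,6-trimethyl-6-(triethylsilyloxy)cyclohexylidene]propanal | CC1(C)C[C@@H](Br)C[C@](C)(O[Si](CC)(CC)CC)/C1=C/CC=O | intermediate
15 | ethynylmagnesium bromide | C#C[Mg]Br | starting material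
16 | (E)-1-[(4R,6S)-4-bromo-2,2,6-trimethyl-6-(triethylsilyloxy)cyclohexylidene]pent-4-yn-3-ol | CC1(C)C[C@@H](Br)C[C@](C)(O[Si](CC)(CC)CC)/C1=C/CC(O)C#C | intermediate
17 | (E)-1-[(4R,6S)-4-bromo-2,2,6-trimethyl-6-(triethylsilyloxy)cyclohexylidene]pent-4-yn-3-one | CC1(C)C[C@@H](Br)C[C@](C)(O[Si](CC)(CC)CC)/C1=C/CC(=O)C#C | intermediate
18 | (6S,7S,9R)-9-bromo-7,11,11-trimethyl-7-(triethylsilyloxy)spiro[5.5]undec-1-en-3-one | CC1(C)C[C@@H](Br)C[C@](C)(O[Si](CC)(CC)CC)[C@@]12C=CC(=O)CC2 | intermediate
19 | (bromomethyl)triphenylphosphonium bromide | BrC[P+](c1ccccc1)(c1ccccc1)c1ccccc1.[Br-] | starting material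
20 | (3E,6S,7S,9R)-9-bromo-3-(bromomethylidene)-7,11,11-trimethyl-7-(triethylsilyloxy)spiro[5.5]undec-1-ene | CC1(C)C[C@@H](Br)C[C@](C)(O[Si](CC)(CC)CC)[C@@]12C=C/C(=C/Br)CC2 | intermediate
21 | (3E,6S,7S,9R)-9-bromo-3-(bromomethylidene)-7,11,11-trimethylspiro[5.5]undec-1-en-7-ol | CC1(C)C[C@@H](Br)C[C@](C)(O)[C@@]12C=C/C(=C/Br)CC2 | target

**Step count.** Total: 13 steps. Longest linear sequence: 13 steps (1 → 21); compounds 9, 15 and 19 are purchased.

**Steps most likely to fail**

Step 11 (key step, new method). The terminal ynone may be consumed by hydride transfer or by solvent addition before the hindered alkene is engaged, and the closure onto an alkyne may be slower than simple reduction of the tertiary radical. The fallback uses known reaction types and sets out from 17. Base-catalysed conjugate addition of methanol (MeOH, cat. DABCO, rt) should give (1E)-5-[(4R,6S)-4-bromo-2,2,6-trimethyl-6-(triethylsilyloxy)cyclohexylidene]-1-methoxypent-1-en-3-one F1, a far more robust acceptor. The established iron-hydride reductive alkene–enone coupling in its intramolecular form (Fe(acac)3, PhSiH3, EtOH, 60 °C; 6-endo-trig radical conjugate addition, same facial control by ring A) should then give (6R,7S,9R)-9-bromo-1-methoxy-7,11,11-trimethyl-7-(triethylsilyloxy)spiro[5.5]undecan-3-one F2. E1cB loss of methanol (DBU, CH2Cl2, rt) rejoins the route at 18.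

Step 4. The reactive conformer of 7 carries the bulky oxyphosphonium axial, anti-periplanar to two axial hydrogens, so E2 elimination to a cyclohexene may outrun substitution. The fallback sets out from 7 and separates activation from displacement. Triflation of the secondary hydroxyl (Tf2O, pyridine, CH2Cl2, −40 °C) should give (4S,6S)-2,2,6-trimethyl-1-oxo-6-(triethylsilyloxy)cyclohexan-4-yl trifluoromethanesulfonate F3, with a much smaller leaving group. Displacement with a soluble, weakly basic bromide (Bu4NBr, toluene, −20 °C → rt) by SN2 with inversion returns to 8.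

Step 12. The basic ylide may enolise the enone, and the kinetic E/Z mixture may leave too little of the E isomer. The fallback sets out from 18 and fixes the geometry in a separate step. Non-basic dibromo-olefination (PPh3, CBr4, toluene, 80 °C) should give (6S,7S,9R)-9-bromo-3-(dibromomethylidene)-7,11,11-trimethyl-7-(triethylsilyloxy)spiro[5.5]undec-1-ene F4. Palladium-catalysed mono-hydrodebromination (Pd(PPh3)4 cat., Bu3SnH, benzene, rt) should then proceed by oxidative addition into the more exposed vinylic C–Br bond, the one syn to the C2–H of the ring alkene and trans to the bulkier C4H2 branch. The bromide syn to C4H2 remains, which is the E isomer, and the route is rejoined at 20.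

**Further compounds**

F1 | step 11 | (1E)-5-[(4R,6S)-4-bromo-2,2,6-trimethyl-6-(triethylsilyloxy)cyclohexylidene]-1-methoxypent-1-en-3-one | CC1(C)C[C@@H](Br)C[C@](C)(O[Si](CC)(CC)CC)/C1=C/CC(=O)/C=C/OC
F2 | step 11 | (6R,7S,9R)-9-bromo-1-methoxy-7,11,11-trimethyl-7-(triethylsilyloxy)spiro[5.5]undecan-3-one | CC1(C)C[C@@H](Br)C[C@](C)(O[Si](CC)(CC)CC)[C@@]12C(OC)CC(=O)CC2
F3 | step 4 | (4S,6S)-2,2,6-trimethyl-1-oxo-6-(triethylsilyloxy)cyclohexan-4-yl trifluoromethanesulfonate | CC1(C)C[C@H](OS(=O)(=O)C(F)(F)F)C[C@](C)(O[Si](CC)(CC)CC)C1=O
F4 | step 12 | (6S,7S,9R)-9-bromo-3-(dibromomethylidene)-7,11,11-trimethyl-7-(triethylsilyloxy)spiro[5.5]undec-1-ene | CC1(C)C[C@@H](Br)C[C@](C)(O[Si](CC)(CC)CC)[C@@]12C=CC(=C(Br)Br)CC2
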